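## Retrosynthetic overview

1. The target comes from its tris(O-benzyl) ether by one global hydrogenolysis at the end.
2. Key cut, both ring A–CH2Ar bonds at once: a ring A 2,6-dibromide (two acceptor carbons) plus 2 × 4-(benzyloxy)benzaldehyde. The carbonyl carbon has its polarity reversed as the N–H hydrazone (a benzyl-anion equivalent that loses N2) under nickel catalysis.
3. The dibromide comes from O-benzyl-3-hydroxy-5,3′-dimethoxybibenzyl by twofold bromination para to each ring A oxygen.
4. The bibenzyl comes from 3-vinylanisole (hydroboration) and O-benzyl-3-bromo-5-methoxyphenol by B-alkyl Suzuki–Miyaura coupling.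
5. No ring is built, since ring A, ring B and both hydroxybenzyl rings are bought as arenes. Ring B is attached to ring A first, then the two hydroxybenzyl rings together.

Assumption: the target SMILES has no stereocentre, stereogenic double bond or stable axis, so the compound is achiral and needs no enantiocontrol; the SMILES (ring A 3-OH and 5-OMe, ring B 3′-OMe) is taken as authoritative over the name.

## Route

Step 1
Reactants: 1 3-bromo-5-methoxyphenol
Product: 2 1-(benzyloxy)-3-bromo-5-methoxybenzene
Conditions: BnBr (1.1 equiv), K2CO3 (1.5 equiv), DMF, rt, 6 h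
Reagents that add atoms: benzyl bromide, BrCc1ccccc1
Why: Williamson ether synthesis; the phenoxide is the only nucleophile present, and the benzyl ether masks the ring A phenol through the later basic, metal-catalysed steps, with no stereocentre formed.

Step 2
Reactants: 2 1-(benzyloxy)-3-bromo-5-methoxybenzene; 3 3-vinylanisole (1-ethenyl-3-methoxybenzene)
Product: 5 1-(benzyloxy)-3-methoxy-5-[2-(3-methoxyphenyl)ethyl]benzene, via B-alkyl-9-BBN borane 4 (not isolated)
Conditions: 3, 9-BBN (0.5 M in THF, 1.1 equiv), 0 °C to rt, 3 h; then 2, Pd(dppf)Cl2 (3 mol%), 3 M aq NaOH (3 equiv), THF, 65 °C, 12 h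
Reagents that add atoms: 9-borabicyclo[3.3.1]nonane (9-BBN), C1CC2CCCC(C1)B2 (its boron and ring stay in intermediate 4 only; 5 keeps one hydrogen from it)
Why: Anti-Markovnikov hydroboration followed by B-alkyl Suzuki–Miyaura coupling; zerovalent palladium formed from Pd(dppf)Cl2 inserts into the single C–Br bond of 2, the hydroxide-activated primary alkylborane transfers its alkyl group, the wide-bite dppf ligand favours reductive elimination over beta-hydride loss, and all ethers are inert.

Step 3
Reactants: 5 1-(benzyloxy)-3-methoxy-5-[2-(3-methoxyphenyl)ethyl]benzene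
Product: 6 1-(benzyloxy)-2,4-dibromo-5-methoxy-3-[2-(3-methoxyphenyl)ethyl]benzene
Conditions: NBS (2.05 equiv), MeCN, −10 °C to rt, dark, 3 h
Reagents that add atoms: N-bromosuccinimide, O=C1CCC(=O)N1Br
Why: Electrophilic aromatic bromination; each position flanking the ethylene chain is para to one ring A oxygen and ortho to the other, so the doubly activated ring A reacts twice before the singly activated ring B or the ortho/ortho position between the two oxygens (the pattern known for 5-alkylresorcinol ethers).

Step 4
Reactants: 6 1-(benzyloxy)-2,4-dibromo-5-methoxy-3-[2-(3-methoxyphenyl)ethyl]benzene; 7 4-(benzyloxy)benzaldehyde (3.0 equiv)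
Product: 11 1-(benzyloxy)-2,4-bis[4-(benzyloxy)benzyl]-5-methoxy-3-[2-(3-methoxyphenyl)ethyl]benzene, via hydrazone 8 (not isolated), via first monobromide 9 (not isolated), via isomeric monobromide 10 (not isolated)
Conditions: 7, N2H4·H2O (3.3 equiv), THF, rt, 1 h, Na2SO4; then 6, Ni(cod)2 (20 mol%), PMe3 (40 mol%), DBU (5 equiv), THF–1,4-dioxane, 80 °C, 24 h, argon
Reagents that add atoms: hydrazine hydrate, NN.O (its nitrogen stays in intermediate 8 only and leaves as N2; 11 keeps only hydrogen from it)
Why: Proposed new method: the closest known reaction is the nickel-catalysed cross-coupling of aldehyde N–H hydrazones with aryl bromides (Wolff–Kishner-type carbonyl umpolung), stretched here to a twofold coupling at two di-ortho-substituted C–Br bonds; zerovalent nickel bearing the small, strongly donating PMe3 inserts into each C–Br bond, DBU deprotonates the nickel-bound hydrazone, loss of N2 turns the former carbonyl carbon (a natural acceptor) into a nickel-bound benzyl donor, and reductive elimination joins it to the former C–Br carbon (also an acceptor) directly at the CH2 oxidation level, with both monobromides converging on 11 and no stereocentre created.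

Step 5
Reactants: 11 1-(benzyloxy)-2,4-bis[4-(benzyloxy)benzyl]-5-methoxy-3-[2-(3-methoxyphenyl)ethyl]benzene
Product: 12 2,4-bis(4-hydroxybenzyl)-5-methoxy-3-[2-(3-methoxyphenyl)ethyl]phenol (the target)
Conditions: H2 (1 atm), 10% Pd/C, EtOAc–MeOH (1:1), rt, 12 h
Reagents that add atoms: none
Why: Catalytic hydrogenolysis cleaves only the three O–CH2Ph bonds, while the two aryl methyl ethers and the diarylmethane and bibenzyl C–C bonds are inert, so all three phenols are released in one operation and there is no stereocentre to scramble.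

## Compound list

1 | 3-bromo-5-methoxyphenol | COc1cc(O)cc(Br)c1 | starting material
2 | 1-(benzyloxy)-3-bromo-5-methoxybenzene | COc1cc(Br)cc(OCc2ccccc2)c1 | intermediate
3 | 3-vinylanisole (1-ethenyl-3-methoxybenzene) | C=Cc1cccc(OC)c1 | starting material
4 | 9-[2-(3-methoxyphenyl)ethyl]-9-borabicyclo[3.3.1]nonane (not isolated) | COc1cccc(CCB2C3CCCC2CCC3)c1 | intermediate
5 | 1-(benzyloxy)-3-methoxy-5-[2-(3-methoxyphenyl)ethyl]benzene | COc1cccc(CCc2cc(OC)cc(OCc3ccccc3)c2)c1 | intermediate
6 | 1-(benzyloxy)-2,4-dibromo-5-methoxy-3-[2-(3-methoxyphenyl)ethyl]benzene | COc1cccc(CCc2c(Br)c(OCc3ccccc3)cc(OC)c2Br)c1 | intermediate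
7 | 4-(benzyloxy)benzaldehyde | O=Cc1ccc(OCc2ccccc2)cc1 | starting material
8 | (E)-4-(benzyloxy)benzaldehyde hydrazone (not isolated) | N/N=C/c1ccc(OCc2ccccc2)cc1 | intermediate
9 | 1-(benzyloxy)-4-[4-(benzyloxy)benzyl]-2-bromo-5-methoxy-3-[2-(3-methoxyphenyl)ethyl]benzene (coupled next to OMe, not isolated) | COc1cccc(CCc2c(Br)c(OCc3ccccc3)cc(OC)c2Cc2ccc(OCc3ccccc3)cc2)c1 | intermediate
10 | 1-(benzyloxy)-2-[4-(benzyloxy)benzyl]-4-bromo-5-methoxy-3-[2-(3-methoxyphenyl)ethyl]benzene (coupled next to OBn, not isolated) | COc1cccc(CCc2c(Cc3ccc(OCc4ccccc4)cc3)c(OCc3ccccc3)cc(OC)c2Br)c1 | intermediate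
11 | 1-(benzyloxy)-2,4-bis[4-(benzyloxy)benzyl]-5-methoxy-3-[2-(3-methoxyphenyl)ethyl]benzene | COc1cccc(CCc2c(Cc3ccc(OCc4ccccc4)cc3)c(OCc3ccccc3)cc(OC)c2Cc2ccc(OCc3ccccc3)cc2)c1 | intermediate
12 | 2,4-bis(4-hydroxybenzyl)-5-methoxy-3-[2-(3-methoxyphenyl)ethyl]phenol (achiral) | COc1cccc(CCc2c(Cc3ccc(O)cc3)c(O)cc(OC)c2Cc2ccc(O)cc2)c1 | target

## Step count and risks

Total step count: 5. Longest linear sequence: 5 (1 → 2 → 5 → 6 → 11 → 12).

**Step 4 (highest risk).** Both C–Br bonds are electron-rich and flanked on both sides. Insertion of nickel or the final reductive elimination may therefore lose out to hydrodebromination or to simple reduction of the hydrazone, and the reaction may stall at 9 and 10.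

The fallback sets out from 6 and comes back at 11. It keeps the carbonyl polarity reversal but swaps the roles, so the crowded partner becomes the donor and the halide is unhindered.
- Compound 6 is dilithiated (t-BuLi, 4.2 equiv, THF, −78 °C) and quenched with DMF to give 4-(benzyloxy)-6-methoxy-2-[2-(3-methoxyphenyl)ethyl]benzene-1,3-dicarbaldehyde F1.
- N2H4·H2O in THF converts this in the flask into the bis-hydrazone of that dialdehyde F2.
- F2 is coupled with commercial 1-(benzyloxy)-4-iodobenzene (2.5 equiv) under Ni(cod)2/PMe3/DBU in THF at 60 °C to give 11.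
- This costs one extra step.

**Step 3.** Bromine could enter ring B (para to its methoxy group) or the position between the two ring A oxygens, giving inseparable isomers.

The fallback sets out from 1 (with borane 4 made as in step 2) and comes back at 6. It brominates the far more activated free phenol and protects afterwards.
- Compound 1 is coupled with 4 (Pd(dppf)Cl2, aq NaOH, 4 equiv, THF, 65 °C) to give 3-methoxy-5-[2-(3-methoxyphenyl)ethyl]phenol F3.
- Br2 (2.0 equiv, CH2Cl2, −30 °C) brominates the two positions flanking the chain, the pattern known for 5-alkylresorcinols, to give 2,4-dibromo-5-methoxy-3-[2-(3-methoxyphenyl)ethyl]phenol F4.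
- BnBr/K2CO3 in DMF then gives 6.
- The step count is unchanged.

**Step 2.** Protodeboronation or beta-hydride elimination of the alkylpalladium species could erode the yield.

The fallback sets out from 2 and 3 and comes back at 5. It forms the bridge as an alkene.
- Heck reaction (Pd(OAc)2, P(o-tol)3, Et3N, DMF, 100 °C) gives (E)-1-(benzyloxy)-3-methoxy-5-[2-(3-methoxyphenyl)ethenyl]benzene F5.
- The alkene is reduced with diimide (TsNHNH2, NaOAc, THF–H2O, reflux), which leaves the benzyl ether untouched, to give 5.
- This costs one extra step.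

## Further compounds

F1 | step 4 | 4-(benzyloxy)-6-methoxy-2-[2-(3-methoxyphenyl)ethyl]benzene-1,3-dicarbaldehyde | COc1cccc(CCc2c(C=O)c(OCc3ccccc3)cc(OC)c2C=O)c1
F2 | step 4 | bis-hydrazone of dialdehyde F1 (E,E) | COc1cccc(CCc2c(/C=N/N)c(OCc3ccccc3)cc(OC)c2/C=N/N)c1
F3 | step 3 | 3-methoxy-5-[2-(3-methoxyphenyl)ethyl]phenol | COc1cccc(CCc2cc(O)cc(OC)c2)c1
F4 | step 3 | 2,4-dibromo-5-methoxy-3-[2-(3-methoxyphenyl)ethyl]phenol | COc1cccc(CCc2c(Br)c(O)cc(OC)c2Br)c1
F5 | step 2 | (E)-1-(benzyloxy)-3-methoxy-5-[2-(3-methoxyphenyl)ethenyl]benzene | COc1cccc(/C=C/c2cc(OC)cc(OCc3ccccc3)c2)c1
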